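**Overview**
- Retrosynthesis: the fused 5-aminobutenolide is cut at N4–C5, C6–Cα and O–C5 in one stroke (seco amino aldehyde + pyruvic acid). Before that C3–C18, the C11 methyl and C9–C9a are cut (two vinylogous Mannich reactions, one enolate methylation).
- Enabling feature: in the butenolide ring fused to the azepane ring, the aminal carbon C5 (bonded to N4 and the lactone O) is at the aldehyde level and the ring carbon C6 is that aldehyde's α-carbon, so CH3–Cα–C(=O)O is a pyruvic acid unit.
- Forward ring order: pyrrolidine (from L-pyroglutamate), spiro lactone ring (joined as a furan at C9–C9a), pendant lactone ring (joined at C3–C18), then azepane and fused butenolide together in the last step.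
- Stereochemistry: the C3 ester steers the first Mannich addition (C9a trans, C9 threo); C11 comes from methylation anti to the pyrrolidine; after decarboxylation C9a steers the second addition (C3 trans, C18 threo); C20 comes from hydrogenation; C5 from equilibration.
- Numbering: pyrrolo[1,2-a]azepine core (C3 pyrrolidine CH, N4, C5 aminal CH, C6–C8, C9 spiro carbon, C9a ring fusion); C11 and C20 carry the lactone methyls, C18 is the pendant carbinol carbon. Target: 3S,5S,9S,9aS,11R,18S,20S.

Key step: step 17

Remark: the C3 carboxyl is carried as a benzyl ester so that one hydrogenation also frees the acid, and the seco amino aldehyde is used as its crude trifluoroacetate. Abbreviations: Boc = tert-butoxycarbonyl, TBDPS = tert-butyldiphenylsilyl, TIPS = triisopropylsilyl.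

**Route**

Step 1
Reactants: 1 benzyl (S)-N-Boc-pyroglutamate
Product: 2 benzyl (2S)-N-Boc-5-hydroxyprolinate (hemiaminal; both C5 epimers)
Conditions: LiBHEt3, THF, −78 °C; then H2O
Reagents that add atoms: none
Why: Partial reduction of an N-acyl lactam: the Boc group makes the ring carbonyl imide-like, so LiBHEt3 at −78 °C should stop at the hemiaminal without touching the benzyl ester or the C2 stereocentre.

Step 2
Reactants: 2 benzyl (2S)-N-Boc-5-hydroxyprolinate
Product: 3 benzyl (2S)-N-Boc-5-methoxyprolinate (both C5 epimers)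
Conditions: MeOH, TsOH (cat.), rt
Reagents that add atoms: methanol, CO
Why: Acid-catalysed N,O-acetal exchange through the N-Boc iminium ion gives a storable methoxy aminal, and the epimer mixture is harmless because this carbon becomes planar again in step 7.

Step 3
Reactants: 4 tetrahydrofuran
Product: 5 tert-butyl(4-iodobutoxy)diphenylsilane
Conditions: TBDPSCl, NaI, MeCN, rt to 55 °C
Reagents that add atoms: tert-butyl(chloro)diphenylsilane, CC(C)(C)[Si](Cl)(c1ccccc1)c1ccccc1; sodium iodide, [Na+].[I-]
Why: Silyl halide–iodide ring opening of a cyclic ether: O-silylation gives an oxonium ion that iodide opens by SN2 attack at the α-carbon.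

Step 4
Reactants: 6 furan; 5 tert-butyl(4-iodobutoxy)diphenylsilane
Product: 8 2-[4-(TBDPSoxy)butyl]furan, via 2-furyllithium 7 (not isolated)
Conditions: n-BuLi, THF, −78 to 0 °C; then 5, −78 °C to rt
Reagents that add atoms: none
Why: α-Lithiation of furan followed by SN2 alkylation of the furyllithium with the primary iodide, the bulky silyl ether being inert to the organolithium at low temperature.

Step 5
Reactants: 8 2-[4-(TBDPSoxy)butyl]furan
Product: 11 5-[4-(TBDPSoxy)butyl]furan-2(5H)-one (racemic), via 5-lithiofuran 9 (not isolated), via dimethyl furylboronate 10 (not isolated)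
Conditions: n-BuLi, THF, −78 to 0 °C; B(OMe)3, −78 °C to rt; 30% aq H2O2, 0 °C to rt
Reagents that add atoms: hydrogen peroxide, OO
Why: Lithiation at the only free α-position, borylation and oxidative exchange of C–B for C–O give the 2-hydroxyfuran, which tautomerises to the butenolide (a 2(3H)-tautomer, if present, converges in step 6).

Step 6
Reactants: 11 5-[4-(TBDPSoxy)butyl]furan-2(5H)-one
Product: 12 5-[4-(TBDPSoxy)butyl]-2-(triisopropylsilyloxy)furan
Conditions: TIPSOTf, Et3N, CH2Cl2, 0 °C
Reagents that add atoms: triisopropylsilyl trifluoromethanesulfonate, CC(C)[Si](C(C)C)(C(C)C)OS(=O)(=O)C(F)(F)F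
Why: Silyl dienol ether formation by soft enolisation aromatises the butenolide to the 2-silyloxyfuran and erases its stereocentre on purpose.

Step 7
Reactants: 3 benzyl (2S)-N-Boc-5-methoxyprolinate; 12 5-[4-(TBDPSoxy)butyl]-2-(triisopropylsilyloxy)furan
Product: 14 benzyl (2S,5S)-N-Boc-5-[(2S)-2-(4-TBDPSoxybutyl)-5-oxo-2,5-dihydrofuran-2-yl]prolinate (2,5-trans; threo), via N-Boc iminium triflate 13 (not isolated)
Conditions: TIPSOTf (10 mol %), CH2Cl2, −78 to 0 °C
Reagents that add atoms: none
Why: Vinylogous Mannich reaction: the silyl triflate ionises the N,O-acetal and the silyloxyfuran attacks through its C5 on the iminium face trans to the C2 ester (sets C9a) in the threo arrangement of the two rings (sets the quaternary C9), the silyl group leaving with the methoxide so that the acid is regenerated.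

Step 8
Reactants: 14 first Mannich adduct
Product: 15 (2S,5S)-N-Boc-5-[(2S)-2-(4-TBDPSoxybutyl)-5-oxotetrahydrofuran-2-yl]proline
Conditions: H2 (1 atm), 10% Pd/C, EtOAc, rt
Reagents that add atoms: none
Why: Heterogeneous hydrogenation saturates the disubstituted butenolide alkene and hydrogenolyses the benzyl ester in one operation, leaving Boc, silyl ether and lactone intact and creating no stereocentre.

Step 9
Reactants: 15 lactone acid
Product: 17 tert-butyl (2S)-2-[(2S)-2-(4-TBDPSoxybutyl)-5-oxotetrahydrofuran-2-yl]-5-methoxypyrrolidine-1-carboxylate (both epimers at the acetal carbon), via acetoxy aminal 16 (not isolated)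
Conditions: PhI(OAc)2, I2, CH2Cl2, rt, visible light; then MeOH
Reagents that add atoms: methanol, CO
Why: Radical oxidative decarboxylation of an N-acyl α-amino acid (acyl hypoiodite fragmentation): the α-amino radical is oxidised to the N-Boc iminium ion, which is trapped by acetate and then methanol, so the carboxyl that has done its stereodirecting work is exchanged for a leaving group at C3.

Step 10
Reactants: 17 methoxy aminal lactone
Product: 19 tert-butyl (2S)-2-[(2S,4R)-2-(4-TBDPSoxybutyl)-4-methyl-5-oxotetrahydrofuran-2-yl]-5-methoxypyrrolidine-1-carboxylate, via lithium enolate 18 (not isolated)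
Conditions: LiN(iPr)2 (LDA), THF, −78 °C; MeI, −78 to −40 °C
Reagents that add atoms: iodomethane, CI
Why: Lactone enolate alkylation: methyl iodide should approach the planar enolate anti to the larger γ-substituent (the branched N-Boc pyrrolidinyl group rather than the unbranched chain), which sets C11 with the methyl trans to the pyrrolidine.

Step 11
Reactants: 20 3-methylfuran-2(5H)-one
Product: 21 3-methyl-2-(triisopropylsilyloxy)furan
Conditions: TIPSOTf, Et3N, CH2Cl2, 0 °C
Reagents that add atoms: triisopropylsilyl trifluoromethanesulfonate, CC(C)[Si](C(C)C)(C(C)C)OS(=O)(=O)C(F)(F)F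
Why: Silyl dienol ether formation by soft enolisation of the butenolide gives the nucleophilic 2-silyloxyfuran.

Step 12
Reactants: 19 α-methyl lactone methoxy aminal; 21 3-methyl-2-(triisopropylsilyloxy)furan
Product: 23 tert-butyl (2S,5S)-2-[(2S,4R)-2-(4-TBDPSoxybutyl)-4-methyl-5-oxotetrahydrofuran-2-yl]-5-[(2S)-4-methyl-5-oxo-2,5-dihydrofuran-2-yl]pyrrolidine-1-carboxylate (2,5-trans; threo), via N-Boc iminium triflate 22 (not isolated)
Conditions: TIPSOTf (10 mol %), CH2Cl2, −78 °C
Reagents that add atoms: none
Why: Vinylogous Mannich reaction: the furan adds through C5 to the iminium carbon C3 on the face trans to the fully substituted substituent at C9a (sets C3) in the threo arrangement (sets C18).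

Step 13
Reactants: 23 second Mannich adduct
Product: 24 tert-butyl (2S,5S)-2-[(2S,4R)-2-(4-TBDPSoxybutyl)-4-methyl-5-oxotetrahydrofuran-2-yl]-5-[(2S,4S)-4-methyl-5-oxotetrahydrofuran-2-yl]pyrrolidine-1-carboxylate
Conditions: H2 (4 atm), 10% Pd/C, EtOAc, rt
Reagents that add atoms: none
Why: Heterogeneous hydrogenation of the trisubstituted butenolide from the face opposite the pyrrolidine at C18 gives the cis-α-methyl lactone and so sets C20.

Step 14
Reactants: 24 bis-lactone silyl ether
Product: 25 N-Boc bis-lactone alcohol (4-hydroxybutyl chain at C9)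
Conditions: HF·pyridine, pyridine, THF, 0 °C to rt
Reagents that add atoms: none
Why: Fluoride cleavage of the silyl ether under buffered acidic conditions that should neither epimerise the α-methyl lactones nor remove the Boc group.

Step 15
Reactants: 25 N-Boc bis-lactone alcohol
Product: 26 N-Boc bis-lactone aldehyde (4-oxobutyl chain at C9)
Conditions: Dess–Martin periodinane, CH2Cl2, 0 °C to rt
Reagents that add atoms: none
Why: Dess–Martin oxidation takes the primary alcohol to the aldehyde and no further under near-neutral conditions.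

Step 16
Reactants: 26 N-Boc bis-lactone aldehyde
Product: 27 seco amino aldehyde trifluoroacetate
Conditions: TFA, CH2Cl2, 0 °C to rt; evaporate, use crude
Reagents that add atoms: trifluoroacetic acid, OC(=O)C(F)(F)F
Why: Acidolysis of the tert-butyl carbamate; the ammonium salt (or its cyclic hemiaminal and iminium forms) is the direct precursor of the enamine of step 17 and is therefore not purified.

Step 17
Reactants: 27 seco amino aldehyde trifluoroacetate; 28 pyruvic acid
Product: 32 target (3S,5S,9S,9aS,11R,18S,20S), via cyclic enamine 29 (not isolated), via enamine aldol adduct 30 (not isolated), via iminium carboxylate 31 (not isolated)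
Conditions: NaOAc, AcOH, 1,4-dioxane, 4 Å MS, 60 °C; pyruvic acid added slowly
Reagents that add atoms: none
Why: Proposed new method: the secondary amine of 27, set free by the buffer, adds to its own aldehyde (7-exo-trig; this closes the azepane ring as a hemiaminal) and loses water to the endocyclic enamine 29, whose nucleophilic C6 adds to the ketone carbonyl of pyruvic acid to give 30; the enamine nitrogen then pushes out the tertiary hydroxyl to give the conjugated iminium carboxylate 31, and the carboxylate oxygen adds to the iminium carbon C5 (5-exo-trig; this closes the butenolide ring). The closest known reaction type is the secondary-amine-mediated condensation of enolisable aldehydes with glyoxylic acid, which gives 5-amino- and 5-hydroxy-2(5H)-furanones by enamine aldol reaction and lactonisation; here pyruvic acid takes the place of glyoxylic acid and the amine is part of the substrate, so the 5-aminobutenolide stage is the end point and not a transient. C5 is the only new stereocentre and is set under thermodynamic control, since the aminal lactone can reopen to 31; it should settle with the lactone oxygen on the azepane face opposite the C1 methylene of the pyrrolidine (H5 and H9a trans). The step needs C–C bond formation at C6 with pyruvic acid as the electrophile and not as an enol nucleophile toward the iminium form (Mannich addition at C5): the tether holds the enamine at N4–C5=C6, C6 is the only enolisable position of the aldehyde, a Mannich adduct can revert whereas removal of water pulls the aldol and lactonisation branch forward, and slow addition limits self-condensation of the keto acid. The amine is too hindered (2,5-disubstituted, next to a quaternary carbon) to be lost as an amide or ketimine of pyruvic acid, and the weakly acidic medium keeps it from opening the two saturated lactones.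

**Compound list**

1 | benzyl (2S)-1-Boc-5-oxopyrrolidine-2-carboxylate (benzyl N-Boc-L-pyroglutamate) | O=C(OCc1ccccc1)[C@@H]1CCC(=O)N1C(=O)OC(C)(C)C | starting material
2 | benzyl (2S)-1-Boc-5-hydroxypyrrolidine-2-carboxylate, both C5 epimers | O=C(OCc1ccccc1)[C@@H]1CCC(O)N1C(=O)OC(C)(C)C | intermediate
3 | benzyl (2S)-1-Boc-5-methoxypyrrolidine-2-carboxylate, both C5 epimers | O=C(OCc1ccccc1)[C@@H]1CCC(OC)N1C(=O)OC(C)(C)C | intermediate
4 | tetrahydrofuran | C1CCOC1 | starting material
5 | tert-butyl(4-iodobutoxy)diphenylsilane | ICCCCO[Si](c1ccccc1)(c1ccccc1)C(C)(C)C | intermediate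
6 | furan | c1ccoc1 | starting material
7 | 2-furyllithium (not isolated) | [Li]c1ccco1 | intermediate
8 | 2-[4-(tert-butyldiphenylsilyloxy)butyl]furan | c1coc(CCCCO[Si](c2ccccc2)(c2ccccc2)C(C)(C)C)c1 | intermediate
9 | 5-lithio-2-[4-(TBDPSoxy)butyl]furan (not isolated) | [Li]c1ccc(CCCCO[Si](c2ccccc2)(c2ccccc2)C(C)(C)C)o1 | intermediate
10 | dimethyl {5-[4-(TBDPSoxy)butyl]furan-2-yl}boronate (not isolated) | COB(OC)c1ccc(CCCCO[Si](c2ccccc2)(c2ccccc2)C(C)(C)C)o1 | intermediate
11 | 5-[4-(TBDPSoxy)butyl]furan-2(5H)-one, racemic | O=C1C=CC(CCCCO[Si](c2ccccc2)(c2ccccc2)C(C)(C)C)O1 | intermediate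
12 | 5-[4-(TBDPSoxy)butyl]-2-(triisopropylsilyloxy)furan | CC(C)[Si](C(C)C)(C(C)C)Oc1ccc(CCCCO[Si](c2ccccc2)(c2ccccc2)C(C)(C)C)o1 | intermediate
13 | (S)-2-benzyloxycarbonyl-1-Boc-1-pyrrolinium triflate (not isolated) | O=C(OCc1ccccc1)[C@@H]1CCC=[N+]1C(=O)OC(C)(C)C.[O-]S(=O)(=O)C(F)(F)F | intermediate
14 | benzyl (2S,5S)-1-Boc-5-[(2S)-2-(4-TBDPSoxybutyl)-5-oxo-2,5-dihydrofuran-2-yl]pyrrolidine-2-carboxylate (2,5-trans, threo) | CC(C)(C)[Si](c1ccccc1)(c1ccccc1)OCCCC[C@]2(C=CC(=O)O2)[C@@H]2CC[C@@H](C(=O)OCc3ccccc3)N2C(=O)OC(C)(C)C | intermediate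
15 | (2S,5S)-1-Boc-5-[(2S)-2-(4-TBDPSoxybutyl)-5-oxotetrahydrofuran-2-yl]pyrrolidine-2-carboxylic acid | CC(C)(C)[Si](c1ccccc1)(c1ccccc1)OCCCC[C@]2(CCC(=O)O2)[C@@H]2CC[C@@H](C(=O)O)N2C(=O)OC(C)(C)C | intermediate
16 | 5-acetoxy N,O-acetal corresponding to 17, epimers at the acetal carbon (not isolated) | CC(C)(C)[Si](c1ccccc1)(c1ccccc1)OCCCC[C@]2(CCC(=O)O2)[C@@H]2CCC(OC(C)=O)N2C(=O)OC(C)(C)C | intermediate
17 | tert-butyl (2S)-2-[(2S)-2-(4-TBDPSoxybutyl)-5-oxotetrahydrofuran-2-yl]-5-methoxypyrrolidine-1-carboxylate, epimers at the acetal carbon | CC(C)(C)[Si](c1ccccc1)(c1ccccc1)OCCCC[C@]2(CCC(=O)O2)[C@@H]2CCC(OC)N2C(=O)OC(C)(C)C | intermediate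
18 | lithium enolate of lactone 17 (not isolated) | CC(C)(C)[Si](c1ccccc1)(c1ccccc1)OCCCC[C@]2(CC=C(O[Li])O2)[C@@H]2CCC(OC)N2C(=O)OC(C)(C)C | intermediate
19 | tert-butyl (2S)-2-[(2S,4R)-2-(4-TBDPSoxybutyl)-4-methyl-5-oxotetrahydrofuran-2-yl]-5-methoxypyrrolidine-1-carboxylate, epimers at the acetal carbon | CC(C)(C)[Si](c1ccccc1)(c1ccccc1)OCCCC[C@]2(C[C@@H](C)C(=O)O2)[C@@H]2CCC(OC)N2C(=O)OC(C)(C)C | intermediate
20 | 3-methylfuran-2(5H)-one | CC1=CCOC1=O | starting material
21 | 3-methyl-2-(triisopropylsilyloxy)furan | Cc1ccoc1O[Si](C(C)C)(C(C)C)C(C)C | intermediate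
22 | N-Boc pyrrolinium triflate derived from 19 (not isolated) | CC(C)(C)[Si](c1ccccc1)(c1ccccc1)OCCCC[C@]2(C[C@@H](C)C(=O)O2)[C@@H]2CCC=[N+]2C(=O)OC(C)(C)C.[O-]S(=O)(=O)C(F)(F)F | intermediate
23 | tert-butyl (2S,5S)-2-[(2S,4R)-2-(4-TBDPSoxybutyl)-4-methyl-5-oxotetrahydrofuran-2-yl]-5-[(2S)-4-methyl-5-oxo-2,5-dihydrofuran-2-yl]pyrrolidine-1-carboxylate (2,5-trans, threo) | CC(C)(C)[Si](c1ccccc1)(c1ccccc1)OCCCC[C@]2(C[C@@H](C)C(=O)O2)[C@@H]2CC[C@@H]([C@@H]3C=C(C)C(=O)O3)N2C(=O)OC(C)(C)C | intermediate
24 | tert-butyl (2S,5S)-2-[(2S,4R)-2-(4-TBDPSoxybutyl)-4-methyl-5-oxotetrahydrofuran-2-yl]-5-[(2S,4S)-4-methyl-5-oxotetrahydrofuran-2-yl]pyrrolidine-1-carboxylate | CC(C)(C)[Si](c1ccccc1)(c1ccccc1)OCCCC[C@]2(C[C@@H](C)C(=O)O2)[C@@H]2CC[C@@H]([C@@H]3C[C@H](C)C(=O)O3)N2C(=O)OC(C)(C)C | intermediate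
25 | N-Boc bis-lactone alcohol (4-hydroxybutyl in place of the silyloxybutyl chain of 24) | OCCCC[C@]1(C[C@@H](C)C(=O)O1)[C@@H]1CC[C@@H]([C@@H]2C[C@H](C)C(=O)O2)N1C(=O)OC(C)(C)C | intermediate
26 | N-Boc bis-lactone aldehyde (4-oxobutyl chain) | O=CCCC[C@]1(C[C@@H](C)C(=O)O1)[C@@H]1CC[C@@H]([C@@H]2C[C@H](C)C(=O)O2)N1C(=O)OC(C)(C)C | intermediate
27 | seco amino aldehyde, trifluoroacetate salt | O=CCCC[C@]1(C[C@@H](C)C(=O)O1)[C@@H]1CC[C@@H]([C@@H]2C[C@H](C)C(=O)O2)N1.OC(=O)C(F)(F)F | intermediate
28 | pyruvic acid | CC(=O)C(=O)O | starting material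
29 | cyclic enamine (N4–C5=C6 in the closed azepine ring) (not isolated) | C1CC[C@]2(C[C@@H](C)C(=O)O2)[C@@H]2CC[C@@H]([C@@H]3C[C@H](C)C(=O)O3)N2C=1 | intermediate
30 | enamine aldol adduct: 2-hydroxy-2-(C6-yl)propanoic acid, mixture at the carbinol carbon (not isolated) | CC(O)(C(=O)O)C1CC[C@]2(C[C@@H](C)C(=O)O2)[C@@H]2CC[C@@H]([C@@H]3C[C@H](C)C(=O)O3)N2C=1 | intermediate
31 | conjugated iminium carboxylate (N4=C5, C6=Cα, carboxylate cis to C5) (not isolated) | C/C(C(=O)[O-])=C1\CC[C@]2(C[C@@H](C)C(=O)O2)[C@@H]2CC[C@@H]([C@@H]3C[C@H](C)C(=O)O3)[N+]2=C1 | intermediate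
32 | CNP0155196.1 (3S,5S,9S,9aS,11R,18S,20S) | CC1=C2CC[C@]3(C[C@@H](C)C(=O)O3)[C@@H]3CC[C@@H]([C@@H]4C[C@H](C)C(=O)O4)N3[C@H]2OC1=O | target

**Step count**
Total: 17 steps. Longest linear sequence: 14 steps (from tetrahydrofuran 4 through steps 3–10 and 12–17).

**Steps most likely to fail**

1. Step 17 (proposed new method). Pyruvic acid may act as an enol nucleophile toward the cyclic iminium form (Mannich addition at C5), or condense with itself faster than the enamine attacks its ketone, so that the C6–Cα bond never forms. The fallback uses known reactions only, sets out from N-Boc aldehyde 26 and fixes the polarity before the amine is freed. Silyl enol ether formation (TMSCl, Et3N, DMF, 80 °C) should give trimethylsilyl enol ether F1. Mukaiyama aldol addition of F1 to commercial tert-butyl pyruvate (BF3·OEt2, CH2Cl2, −78 °C) forms the C6–Cα bond and gives tert-butyl hydroxy ester aldehyde F2 as a diastereomer mixture that does not matter, since both new centres become trigonal later. TFA in CH2Cl2 then removes the Boc group and the tert-butyl ester together to give amino aldehyde hydroxy acid trifluoroacetate F3. Warmed in the buffer of step 17 without pyruvic acid, it should close to the enamine and so come back to the route at aldol adduct 30, which goes on through 31 to target 32; dehydration of a β-hydroxy carbonyl compound and aminal lactone formation from a 4-oxo-2-enoic acid and a secondary amine are ordinary reactions.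

2. Step 7. Attack through the substituted C5 of furan 12 on the ring iminium ion may be slow at the congested centre, so that reaction through C3 of the furan, loss of the silyl group or weak threo control take over. The fallback sets out from methoxy aminal 3 and builds the fully substituted carbon in two stages. Vinylogous Mannich reaction of 3 with commercial 2-(trimethylsilyloxy)furan (TMSOTf cat., CH2Cl2, −78 °C) should give the unsubstituted butenolide adduct F4 (the configuration at its butenolide carbon is of no consequence), and TIPSOTf/Et3N turns it into the 5-pyrrolidinyl-2-silyloxyfuran F5. Iodide 5 is converted by Kornblum oxidation (DMSO, NaHCO3, heat) into 4-(tert-butyldiphenylsilyloxy)butanal F6. Vinylogous Mukaiyama aldol addition of F5 to F6 (BF3·OEt2, CH2Cl2, −78 °C) then forms the C9–C8 bond with an unbranched aldehyde as the electrophile; attack anti to the N-Boc group, in the conformer that keeps the C9a hydrogen in the furan plane (allylic 1,3-strain), should give carbinol F7 with the required configuration at C9. Dehydration with Burgess reagent (the only β-hydrogens are on C7) gives diene F8. The conditions of step 8 (H2, Pd/C) saturate both alkenes and cleave the benzyl ester, so the sequence comes back to the route at acid 15.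

3. Step 10. The enolate may not discriminate well between its two faces, because both γ-substituents are carbon groups, and double methylation may compete. The fallback sets out from lactone 17 and replaces substrate-controlled C–C bond formation by catalyst-controlled C–H bond formation. The lithium enolate 18 is trapped with Eschenmoser's salt (dimethylmethyleneiminium iodide) to give Mannich base F9, which is quaternised with MeI to methiodide F10 and eliminated with NaHCO3 to α-methylene lactone F11. Asymmetric hydrogenation with Ru(OAc)2(BINAP) (H2, MeOH/CH2Cl2), using the ligand antipode that delivers hydrogen to the face syn to the pyrrolidine (both antipodes are available and would be tested), should give α-methyl lactone 19, where the sequence comes back to the route.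

**Further compounds**

F1 | step 17 | trimethylsilyl enol ether of aldehyde 26 (E/Z mixture) | C[Si](C)(C)OC=CCC[C@]1(C[C@@H](C)C(=O)O1)[C@@H]1CC[C@@H]([C@@H]2C[C@H](C)C(=O)O2)N1C(=O)OC(C)(C)C
F2 | step 17 | tert-butyl 2-hydroxy-2-methyl-3-formyl ester (Mukaiyama aldol adduct at C6, N-Boc, diastereomer mixture) | CC(O)(C(=O)OC(C)(C)C)C(C=O)CC[C@]1(C[C@@H](C)C(=O)O1)[C@@H]1CC[C@@H]([C@@H]2C[C@H](C)C(=O)O2)N1C(=O)OC(C)(C)C
F3 | step 17 | amino aldehyde hydroxy acid, trifluoroacetate salt | CC(O)(C(=O)O)C(C=O)CC[C@]1(C[C@@H](C)C(=O)O1)[C@@H]1CC[C@@H]([C@@H]2C[C@H](C)C(=O)O2)N1.OC(=O)C(F)(F)F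
F4 | step 7 | benzyl (2S,5S)-1-Boc-5-(5-oxo-2,5-dihydrofuran-2-yl)pyrrolidine-2-carboxylate | O=C1C=CC(O1)[C@@H]1CC[C@@H](C(=O)OCc2ccccc2)N1C(=O)OC(C)(C)C
F5 | step 7 | benzyl (2S,5S)-1-Boc-5-[5-(triisopropylsilyloxy)furan-2-yl]pyrrolidine-2-carboxylate | CC(C)[Si](C(C)C)(C(C)C)Oc1ccc(o1)[C@@H]1CC[C@@H](C(=O)OCc2ccccc2)N1C(=O)OC(C)(C)C
F6 | step 7 | 4-(tert-butyldiphenylsilyloxy)butanal | O=CCCCO[Si](c1ccccc1)(c1ccccc1)C(C)(C)C
F7 | step 7 | vinylogous aldol carbinol (C8 hydroxyl, mixture at C8) | CC(C)(C)[Si](c1ccccc1)(c1ccccc1)OCCCC(O)[C@]2(C=CC(=O)O2)[C@@H]2CC[C@@H](C(=O)OCc3ccccc3)N2C(=O)OC(C)(C)C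
F8 | step 7 | diene with (E)-C7=C8 alkene | CC(C)(C)[Si](c1ccccc1)(c1ccccc1)OCC/C=C/[C@]2(C=CC(=O)O2)[C@@H]2CC[C@@H](C(=O)OCc3ccccc3)N2C(=O)OC(C)(C)C
F9 | step 10 | α-(dimethylaminomethyl) lactone (Mannich base) | CC(C)(C)[Si](c1ccccc1)(c1ccccc1)OCCCC[C@]2(CC(CN(C)C)C(=O)O2)[C@@H]2CCC(OC)N2C(=O)OC(C)(C)C
F10 | step 10 | methiodide of the Mannich base | CC(C)(C)[Si](c1ccccc1)(c1ccccc1)OCCCC[C@]2(CC(C[N+](C)(C)C)C(=O)O2)[C@@H]2CCC(OC)N2C(=O)OC(C)(C)C.[I-]
F11 | step 10 | α-methylene lactone | CC(C)(C)[Si](c1ccccc1)(c1ccccc1)OCCCC[C@]2(CC(=C)C(=O)O2)[C@@H]2CCC(OC)N2C(=O)OC(C)(C)C
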